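## The problem

Target 27 is a daucane ester. Cyclopentane ring A (C1–C5) and cycloheptane ring B (C1, C5–C10) share the C1–C5 bond in a trans fusion, with the angular methyl on C1 and the hydrogen on C5 on opposite faces. It has six stereocentres, (1R,4R,5S,6S,8R,9S): the all-carbon quaternary C1, the tertiary C4 carrying isopropyl and the vanilloyloxy group, the ring-fusion methine C5, the secondary carbinol C6 and the epoxide carbons C8 and C9. The C1 methyl and the C4 oxygen lie on one face; the C5 hydrogen, the C6 hydroxyl and the epoxide oxygen lie on the other. C1, C4 and C5 are contiguous, two are fully substituted and none can be corrected later, so they must come from one controlled event. Once they are fixed the rest can be relayed: the C4 oxygen can deliver hydride to a C6 ketone and place the C6 hydroxyl anti to itself, and the C6 hydroxyl, homoallylic to C8=C9, can then guide the epoxide oxygen to its own face. The ester is the awkward function: it sits on a tertiary alcohol between isopropyl and the ring fusion, next to a far more reactive secondary hydroxyl, and it has to be made before the epoxide, which is acid-labile and whose rear face is within reach of a C4 alkoxide. With C6 at the ketone level the C4 oxygen is the β-oxygen of an aldol, so strong base there invites retro-aldol cleavage or elimination, and the phenol must stay masked through acylation and oxidation. A short entry is possible because C1 and C4 are both bonded to C5: a cycloheptene with a C5=C1 double bond and an isobutyryl group on C5 is an enone whose β-carbon (C1) and carbonyl carbon (C4) are exactly the ring A atoms that the missing pair C2–C3 must bridge, and an alkyne can supply that pair.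

## Retrosynthesis

**Epoxide and phenol (27 ⇒ 26 ⇒ 25).** The last bonds cut are the two C–O bonds of the epoxide and the phenol O–H. This leads through benzyl-protected epoxide 26 to homoallylic alcohol 25. Epoxidation is placed this late because an earlier epoxide would face the tertiary C4 alkoxide of the acylation, which sits on the face from which the epoxide can be opened. The precursor lacks two stereocentres. The forward reaction must place oxygen on the face of the C6 hydroxyl, and the final hydrogenolysis must spare epoxide and ester.

**Ester (25 ⇒ 24 ⇒ 18 + 22).** The ester C–O bond at C4 is cut, giving mono-silyl ether 18 and acid chloride 22, which comes from vanillic acid 19 through acid 21. Carrying the aroyl group from an earlier stage would put a β-acyloxy group next to the C6 ketone of 16 and invite elimination. The silyl group on O6 in 24 only singles out the tertiary hydroxyl. The forward step asks a hindered tertiary alkoxide (23) to be acylated without silyl migration.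

**C6 configuration (18 ⇒ 17 ⇒ 16 ⇒ 15).** No skeletal bond is cut; the C6–H bond is exchanged. Diol 17 is traced through hydroxy ketone 16 to the C6 epimer 15. This detour is accepted because the C6 oxygen has to stand on the face of the angular methyl while it steers the ring A annulation. An oxidation and reduction is preferred to a displacement at a hindered secondary carbon flanked by the ring fusion. The forward reduction must deliver hydride from the face of the C4 oxygen.

**Ring A saturation and silyl removal (15 ⇒ 14 ⇒ 13).** The C2–H and C3–H bonds are cut back to the C2=C3 alkene of diene diol 14, and the C3–H and both O–H bonds to the silyl groups of 13. This costs two steps, but it is what allows an alkyne to serve as the two-carbon unit. The forward reactions must remove a vinylic silicon next to a tertiary alcohol and reduce the disubstituted ring A alkene while leaving C8=C9.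

**Ring A (13 ⇒ 11 + 12).** C1–C2 and C3–C4 are cut together, giving enone 11 and trimethylsilylacetylene 12. Compared with cutting C4–C5 or C1–C5, this removes the quaternary carbon, the tertiary carbinol and the ring-fusion stereocentre at once. It leaves a monocyclic precursor with one stereocentre, and it keeps isopropyl on the carbon where it ends. The forward reaction must join the unsubstituted alkyne carbon to the fully substituted β-carbon anti to the C6 silyloxy group, protonate C5 on the same face and close the ring onto a hindered ketone.

**Acyl group (11 ⇒ 10 ⇒ 7 + 8).** The C4–C5 bond is cut to alkenyl bromide 7 and isobutyraldehyde 8, joined through alkenyllithium 9 and oxidised from alcohol 10. An aldehyde is chosen over an acyl donor because the alkenyl metal is flanked on both sides. The forward steps ask only for halogen–lithium exchange, addition and a neutral oxidation.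

**Carbinol stereocentre (7 ⇒ 6 ⇒ 5 ⇒ 4).** The only stereocentre of the precursor is traced to bromo dienone 5 by asymmetric reduction and from there to racemic alcohol 4. A 2-bromo enone is the substrate class for which catalyst-controlled hydride delivery is most dependable, so redox recycling of 4 is preferred to a resolution that discards half the material.

**Seven-membered ring (4 ⇒ 3 ⇒ 2 ⇒ 1).** The ring is contracted: C2 of 4 is removed as a carbene carbon from dibromocyclopropane 3, which comes from diene 2 and so from p-xylene 1. This one-carbon ring expansion places the bromine, the hydroxyl, both methyl groups and both alkenes in three steps. The forward opening must capture the allyl cation at its CH terminus.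

## Roads not taken

**Alternative 1:** Ring B would be cut at C7–C8 and C1–C10. Forward, a chiral dirhodium catalyst such as Rh2(S-DOSP)4 decomposes methyl 2-diazobut-3-enoate A3 on 2-(1-ethoxyethenyl)-3-methylcyclopent-2-en-1-one A2. Cyclopropanation of the enol ether alkene makes C7–C8, and Cope rearrangement of the cis-divinylcyclopropane closes ring B at C1–C10. The product is methyl 4-ethoxy-8a-methyl-3-oxo-1,2,3,5,8,8a-hexahydroazulene-6-carboxylate A1, with C1 set.
- Merits: the reaction type is established, a catalyst fixes the absolute configuration, C8=C9 and the C6 oxygen are in place, and no stereocentre has to be inverted later.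
- Weak points: the Cope step must end on the fully substituted β-carbon of a cyclopentenone, and A3 tends to cyclise before it meets the metal. Everything that separates A1 from the target is still to be done: the ester on C8 must become a methyl group without moving C8=C9, isopropyl must add to the hindered, enolisable C4 carbonyl of a vinylogous ester, and C5 must be set trans next to what becomes a β-hydroxy ketone.
- Comparison: in precedent for the key step and in the source of chirality this road is the stronger one. The chosen plan sets against it that after 13 no carbon–carbon bond and none of C1, C4, C5 remains to be made, whereas A1 needs several further skeleton-level operations on crowded centres, so the route would not be shorter.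

**Alternative 2:** Ring A would be cut at C4–C5 together with the O–C6 bond. Forward, 3-(1,5-dimethylcyclohepta-2,5-dien-1-yl)propanal oxime A5, with C1 already set, is oxidised with NaOCl to the nitrile oxide. This adds across the neighbouring C5=C6 alkene and gives the ring A-fused isoxazoline A4 (C4 as the C=N carbon, ring oxygen on C6).
- Merits: intramolecular nitrile oxide cycloaddition is dependable and metal-free, and it places O6 on the correct face relative to the C1 methyl, so C6 needs no inversion. N–O cleavage then reveals the C4 ketone and C6 hydroxyl.
- Weak points: the addition is suprafacial, so with O6 correct the fusion comes out cis (C5 epimeric). C5 would have to be epimerised α to the C4 ketone of a β-hydroxy ketone, where dehydration competes. Isopropyl must still be added to that ketone with the right facial sense. The quaternary stereocentre of A5 must be made enantioselectively beforehand on a ring with few handles.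
- Comparison: this road has the more reliable key step and gets C6 right first time. The chosen plan sets against it that it creates C1 rather than presupposing it, carries isopropyl into the ring closure and gives the trans fusion directly. Its price is the two-step C6 inversion and a key step without precedent.

**Alternative 3:** No ring is built at the key stage; a cis-fused decalin is rearranged. The precursor is 6-hydroxy-1,8-dimethyl-4-(propan-2-yl)-4-(triethylsilyloxy)bicyclo[4.4.0]dec-8-en-5-yl methanesulfonate A7. With KOt-Bu or Et2AlCl, C1 migrates from C6 to C5 with inversion at C5 and C6 becomes a ketone. One six-membered ring contracts to ring A and the other expands to ring B, giving 4-(triethylsilyloxy)dauc-8-en-6-one A6.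
- Merits: the shift is stereospecific and of a known type. A6 has C1, C4 and C5 as in the target and is the silyl ether of intermediate 16, so it would join the chosen end-game directly without a C6 inversion.
- Weak points: the difficulty moves into A7, a decalin with four contiguous stereocentres, three of them fully substituted. Its secondary hydroxyl between two such carbons must be sulfonylated. The migrating bond must lie antiperiplanar to the leaving group in a mobile cis-decalin, and the C6–C7 bond can migrate instead.
- Comparison: the key step itself is safer and stereochemically more certain than that of the chosen plan. The chosen plan sets against it the simplicity of its precursor: 11 has one stereocentre and is eight steps from p-xylene, while A7 needs a longer, separately controlled synthesis.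

Key step: step 9

Remark: the target is taken exactly as drawn, with the vanilloyl group on the tertiary C4 oxygen and the C6 hydroxyl free; daucane numbering is used (ring A C1–C5, ring B C1 and C5–C10, methyl on C1 and C8, isopropyl on C4).

## Route

Step 1
Reactants: 1 p-xylene
Product: 2 1,4-dimethylcyclohexa-1,4-diene
Conditions: Li, NH3(l), EtOH, Et2O, −78 to −33 °C
Reagents that add atoms: none
Why: Birch reduction; the radical anion of a 1,4-dialkylbenzene is protonated at the unsubstituted carbons, so both methyl groups end on the alkene carbons of the skipped diene.

Step 2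
Reactants: 2 1,4-dimethylcyclohexa-1,4-diene
Product: 3 7,7-dibromo-1,4-dimethylbicyclo[4.1.0]hept-3-ene (racemic)
Conditions: CHBr3 (1 equiv), KOt-Bu, pentane, 0 °C
Reagents that add atoms: bromoform, BrC(Br)Br
Why: α-Elimination gives dibromocarbene, which adds stereospecifically to an electron-rich trisubstituted alkene; the two alkenes of 2 are equivalent, and keeping bromoform as the limiting reagent should stop the reaction at the mono-adduct.

Step 3
Reactants: 3 7,7-dibromo-1,4-dimethylbicyclo[4.1.0]hept-3-ene
Product: 4 2-bromo-3,6-dimethylcyclohepta-2,5-dien-1-ol (racemic)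
Conditions: AgClO4, acetone–H2O, rt to 50 °C, dark
Reagents that add atoms: water, O
Why: Silver-assisted loss of the endo bromide with concerted disrotatory cyclopropyl-to-allyl opening gives the 2-bromocycloheptadienyl cation, which water should capture at its CH terminus so that the tetrasubstituted bromoalkene is kept; this is the established ring expansion of dibromocarbene adducts of cycloalkenes to 2-bromocycloalk-2-enols.

Step 4
Reactants: 4 2-bromo-3,6-dimethylcyclohepta-2,5-dien-1-ol
Product: 5 2-bromo-3,6-dimethylcyclohepta-2,5-dien-1-one
Conditions: Dess–Martin periodinane, pyridine, CH2Cl2, 0 °C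
Reagents that add atoms: none
Why: Dess–Martin oxidation of a secondary allylic alcohol; the pyridine buffer and low temperature should keep the β,γ-alkene (C5=C6 of the ring) from moving into conjugation with the new ketone.

Step 5
Reactants: 5 2-bromo-3,6-dimethylcyclohepta-2,5-dien-1-one
Product: 6 (1R)-2-bromo-3,6-dimethylcyclohepta-2,5-dien-1-ol
Conditions: (S)-1-methyl-3,3-diphenyltetrahydro-1H,3H-pyrrolo[1,2-c][1,3,2]oxazaborole (CBS catalyst, 10 mol%), catecholborane, toluene, −78 °C
Reagents that add atoms: none
Why: Corey–Bakshi–Shibata reduction: 2-bromo enones are established substrates, the bromoalkenyl arm acting as the large group as phenyl does in aryl ketones, so the (S)-catalyst should give the (R)-alcohol (the enantiomeric catalyst would be used if the sense proved opposite); catecholborane at −78 °C should not hydroborate the isolated alkene.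

Step 6
Reactants: 6 (1R)-2-bromo-3,6-dimethylcyclohepta-2,5-dien-1-ol
Product: 7 [(1R)-2-bromo-3,6-dimethylcyclohepta-2,5-dien-1-yl]oxy(tert-butyl)dimethylsilane
Conditions: TBSCl, imidazole, DMF, rt
Reagents that add atoms: tert-butyldimethylsilyl chloride, CC(C)(C)[Si](C)(C)Cl
Why: Standard silylation of a secondary allylic alcohol; the silyl ether protects the carbinol from the organolithium of step 7 and is the bulky group that later shields one face of the enone.

Step 7
Reactants: 7 [(1R)-2-bromo-3,6-dimethylcyclohepta-2,5-dien-1-yl]oxy(tert-butyl)dimethylsilane; 8 isobutyraldehyde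
Product: 10 1-[(7R)-7-(tert-butyldimethylsilyloxy)-2,5-dimethylcyclohepta-1,4-dien-1-yl]-2-methylpropan-1-ol (both carbinol epimers), via alkenyllithium 9 (not isolated)
Conditions: t-BuLi (2.1 equiv), THF, −78 °C; then 8, −78 °C
Reagents that add atoms: none
Why: Lithium–bromine exchange on an alkenyl bromide with two equivalents of t-BuLi outruns deprotonation at −78 °C, and β-elimination of the silyloxy group would require a seven-membered cyclic allene; alkenyllithium 9 adds to the aldehyde, and the new carbinol centre does not matter because it is oxidised in step 8.

Step 8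
Reactants: 10 1-[(7R)-7-(tert-butyldimethylsilyloxy)-2,5-dimethylcyclohepta-1,4-dien-1-yl]-2-methylpropan-1-ol
Product: 11 1-[(7R)-7-(tert-butyldimethylsilyloxy)-2,5-dimethylcyclohepta-1,4-dien-1-yl]-2-methylpropan-1-one
Conditions: Dess–Martin periodinane, pyridine, CH2Cl2, 0 °C to rt
Reagents that add atoms: none
Why: Dess–Martin oxidation of an allylic secondary alcohol to the tetrasubstituted enone under buffered, non-enolising conditions, so the skipped diene should not isomerise.

Step 9
Reactants: 11 1-[(7R)-7-(tert-butyldimethylsilyloxy)-2,5-dimethylcyclohepta-1,4-dien-1-yl]-2-methylpropan-1-one; 12 trimethylsilylacetylene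
Product: 13 6-(tert-butyldimethylsilyloxy)-3-(trimethylsilyl)dauca-2,8-dien-4-ol (trans-fused; C1 methyl, C4 hydroxyl and C6 silyloxy on one face; C5 hydrogen and isopropyl on the other)
Conditions: Ni(cod)2 (20 mol%), PBu3 (40 mol%), Et3B (3 equiv), MeOH–THF, 50 °C, slow addition of 12
Reagents that add atoms: none
Why: Proposed new method: zerovalent nickel carrying PBu3 binds the s-cis enone of 11 and alkyne 12 and undergoes oxidative cyclisation to a seven-membered nickel O-enolate in which C1–C2 has formed and silicon sits on the nickel-bound carbon C3, the usual regiochemistry of silylalkynes and the one that brings the unhindered CH terminus to the carbon that becomes quaternary. Methanol held on nickel protonates the enolate at C5 from the face carrying the metallacycle, the alkenylnickel then adds to the freed isopropyl ketone (C3–C4, 5-exo-trig closure of ring A), and Et3B exchanges an ethyl group onto divalent nickel, after which β-hydride and reductive elimination return zerovalent nickel. The closest known reaction type is the nickel-catalysed reductive [3+2] cycloaddition of enals and enones with alkynes to cyclopentenols, which has not been shown for a tetrasubstituted enone that must form a quaternary carbon. C1 is controlled by the C6 silyloxy group, which should sit pseudoaxial to avoid A(1,2) strain with the isobutyryl group and so block one face of C5=C1, making the alkyne bond anti to it. C5 follows from C1 because the proton arrives on the face of the new C1–C2 bond, which gives the trans fusion. C4 is set in the ring closure, where the carbonyl should turn its oxygen toward the face of the angular methyl and the C6 silyloxy group and its isopropyl group away from both. The step needs chemoselectivity for the conjugated over the isolated C8=C9 alkene, secured because only the oxa-diene can become a nickel enolate, and ring closure rather than protonation of the alkenylnickel, favoured by the ketone being held five atoms away and by slow addition of 12, which also curbs alkyne oligomerisation.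

Step 10
Reactants: 13 6-(tert-butyldimethylsilyloxy)-3-(trimethylsilyl)dauca-2,8-dien-4-ol
Product: 14 dauca-2,8-diene-4,6-diol (configuration as in 13)
Conditions: TBAF (5 equiv), THF, 60 °C
Reagents that add atoms: none
Why: Fluoride cleaves the C6 silyl ether, and the C4 alkoxide attacks the neighbouring silicon to give a pentacoordinate siliconate that releases the alkenyl carbon (Brook-type C-to-O shift) for protonation with retention: the hydroxyl-assisted protodesilylation known for 2-silyl allylic alcohols; the competing Peterson-type elimination is excluded because it would give a cyclic allene.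

Step 11
Reactants: 14 dauca-2,8-diene-4,6-diol
Product: 15 (1R,4R,5S,6R)-dauc-8-ene-4,6-diol (C6 epimer of 17)
Conditions: 2-nitrobenzenesulfonylhydrazide, Et3N, CH2Cl2, rt
Reagents that add atoms: none
Why: Diimide transfers H2 in a concerted syn fashion at rates that fall steeply with alkene substitution, so the cis-disubstituted cyclopentene C2=C3 should be reduced well before the trisubstituted C8=C9; no metal is present to migrate the remaining alkene or cleave the allylic C4–O bond, and no stereocentre is formed.

Step 12
Reactants: 15 (1R,4R,5S,6R)-dauc-8-ene-4,6-diol
Product: 16 (1R,4R,5R)-4-hydroxydauc-8-en-6-one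
Conditions: Dess–Martin periodinane, pyridine, CH2Cl2, 0 °C
Reagents that add atoms: none
Why: Dess–Martin oxidation: only the secondary C6 hydroxyl can be oxidised, and the neutral buffered medium should avoid retro-aldol cleavage or dehydration of the β-hydroxy ketone and leave C5 unepimerised.

Step 13
Reactants: 16 (1R,4R,5R)-4-hydroxydauc-8-en-6-one
Product: 17 (1R,4R,5S,6S)-dauc-8-ene-4,6-diol
Conditions: Me4NBH(OAc)3, MeCN–AcOH, −30 to 0 °C
Reagents that add atoms: none
Why: Evans–Saksena hydroxyl-directed reduction: the tertiary C4 hydroxyl exchanges an acetate on boron and hydride is delivered through a six-membered transition state from the face of O4, so the new C6 hydroxyl should appear on the opposite face, cis to the C5 hydrogen, as in the target; the reagent is too weak to reduce the ketone intermolecularly.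

Step 14
Reactants: 17 (1R,4R,5S,6S)-dauc-8-ene-4,6-diol
Product: 18 (1R,4R,5S,6S)-6-(triethylsilyloxy)dauc-8-en-4-ol
Conditions: TESCl, imidazole, DMF, 0 °C
Reagents that add atoms: chlorotriethylsilane, CC[Si](CC)(CC)Cl
Why: Silylation with TESCl and imidazole distinguishes the secondary C6 hydroxyl from the tertiary C4 hydroxyl, which stays free for acylation.

Step 15
Reactants: 19 vanillic acid
Product: 21 4-(benzyloxy)-3-methoxybenzoic acid, via benzyl 4-(benzyloxy)-3-methoxybenzoate 20 (not isolated)
Conditions: BnBr (2.2 equiv), K2CO3, DMF, 60 °C; then NaOH, MeOH–H2O, 65 °C; HCl work-up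
Reagents that add atoms: benzyl bromide, BrCc1ccccc1
Why: Williamson benzylation of both the phenol and the carboxylate, then saponification of the benzyl ester in the same flask; the aryl benzyl ether survives hydroxide.

Step 16
Reactants: 21 4-(benzyloxy)-3-methoxybenzoic acid
Product: 22 4-(benzyloxy)-3-methoxybenzoyl chloride
Conditions: (COCl)2, cat. N,N-dimethylformamide, CH2Cl2, 0 °C to rt
Reagents that add atoms: oxalyl chloride, ClC(=O)C(=O)Cl
Why: Acid chloride formation through chloroiminium (Vilsmeier-type) activation; the two ether groups are inert and the volatile by-products leave on evaporation.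

Step 17
Reactants: 18 (1R,4R,5S,6S)-6-(triethylsilyloxy)dauc-8-en-4-ol; 22 4-(benzyloxy)-3-methoxybenzoyl chloride
Product: 24 (1R,4R,5S,6S)-6-(triethylsilyloxy)dauc-8-en-4-yl 4-(benzyloxy)-3-methoxybenzoate, via lithium alkoxide 23 (not isolated)
Conditions: n-BuLi (1.05 equiv), THF, −78 °C; then 22, −78 °C to rt
Reagents that add atoms: none
Why: O-Acylation of a pre-formed lithium tertiary alkoxide with an aroyl chloride, the standard answer to alcohols that resist amine-catalysed acylation; O4 and the O6 silyl ether lie on opposite faces, so silyl migration to the alkoxide is geometrically disfavoured, and no centre in 23 is epimerisable.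

Step 18
Reactants: 24 (1R,4R,5S,6S)-6-(triethylsilyloxy)dauc-8-en-4-yl 4-(benzyloxy)-3-methoxybenzoate
Product: 25 (1R,4R,5S,6S)-6-hydroxydauc-8-en-4-yl 4-(benzyloxy)-3-methoxybenzoate
Conditions: HF·pyridine, pyridine, THF, 0 °C to rt
Reagents that add atoms: none
Why: Buffered HF·pyridine cleaves the triethylsilyl ether of a secondary alcohol without touching the tertiary ester, the benzyl ether or the alkene.

Step 19
Reactants: 25 (1R,4R,5S,6S)-6-hydroxydauc-8-en-4-yl 4-(benzyloxy)-3-methoxybenzoate
Product: 26 (1R,4R,5S,6S,8R,9S)-8,9-epoxy-6-hydroxydaucan-4-yl 4-(benzyloxy)-3-methoxybenzoate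
Conditions: VO(acac)2 (5 mol%), t-BuOOH, CH2Cl2, 0 °C to rt
Reagents that add atoms: tert-butyl hydroperoxide, CC(C)(C)OO
Why: Hydroxyl-directed epoxidation: the C6 hydroxyl, homoallylic to C8=C9, binds the pentavalent vanadium tert-butylperoxide and delivers oxygen to its own face, which is also the face remote from the angular methyl, so direction and steric bias are matched and set C8 and C9 together; the ester and benzyl ether are inert.

Step 20
Reactants: 26 (1R,4R,5S,6S,8R,9S)-8,9-epoxy-6-hydroxydaucan-4-yl 4-(benzyloxy)-3-methoxybenzoate
Product: 27 (1R,4R,5S,6S,8R,9S)-8,9-epoxy-6-hydroxydaucan-4-yl 4-hydroxy-3-methoxybenzoate (CNP0315707.1)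
Conditions: H2 (1 atm), Pd/C, EtOAc, rt
Reagents that add atoms: none
Why: Hydrogenolysis of an aryl benzyl ether over Pd/C under neutral conditions; the trialkyl-substituted epoxide, which is neither benzylic nor allylic, and the ester are expected to remain.

## Compound list

1 | p-xylene | Cc1ccc(C)cc1 | starting material
2 | 1,4-dimethylcyclohexa-1,4-diene | CC1=CCC(C)=CC1 | intermediate
3 | 7,7-dibromo-1,4-dimethylbicyclo[4.1.0]hept-3-ene (racemic, cis ring fusion) | CC1=CCC2(C)C(C1)C2(Br)Br | intermediate
4 | 2-bromo-3,6-dimethylcyclohepta-2,5-dien-1-ol (racemic) | CC1=C(Br)C(O)CC(C)=CC1 | intermediate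
5 | 2-bromo-3,6-dimethylcyclohepta-2,5-dien-1-one | CC1=C(Br)C(=O)CC(C)=CC1 | intermediate
6 | (1R)-2-bromo-3,6-dimethylcyclohepta-2,5-dien-1-ol | BrC1=C(C)CC=C(C)C[C@H]1O | intermediate
7 | [(1R)-2-bromo-3,6-dimethylcyclohepta-2,5-dien-1-yl]oxy(tert-butyl)dimethylsilane | BrC1=C(C)CC=C(C)C[C@H]1O[Si](C)(C)C(C)(C)C | intermediate
8 | isobutyraldehyde | CC(C)C=O | starting material
9 | [(7R)-7-(tert-butyldimethylsilyloxy)-2,5-dimethylcyclohepta-1,4-dien-1-yl]lithium (formed in the flask) | [Li]C1=C(C)CC=C(C)C[C@H]1O[Si](C)(C)C(C)(C)C | intermediate
10 | 1-[(7R)-7-(tert-butyldimethylsilyloxy)-2,5-dimethylcyclohepta-1,4-dien-1-yl]-2-methylpropan-1-ol (both carbinol epimers) | CC(C)C(O)C1=C(C)CC=C(C)C[C@H]1O[Si](C)(C)C(C)(C)C | intermediate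
11 | 1-[(7R)-7-(tert-butyldimethylsilyloxy)-2,5-dimethylcyclohepta-1,4-dien-1-yl]-2-methylpropan-1-one | CC(C)C(=O)C1=C(C)CC=C(C)C[C@H]1O[Si](C)(C)C(C)(C)C | intermediate
12 | trimethylsilylacetylene | C#C[Si](C)(C)C | starting material
13 | 6-(tert-butyldimethylsilyloxy)-3-(trimethylsilyl)dauca-2,8-dien-4-ol (trans-fused; C1 methyl, C4 OH and C6 silyloxy on one face; C5 H and isopropyl on the other) | O[C@@]2(C(C)C)C([Si](C)(C)C)=C[C@]3(C)CC=C(C)C[C@@H](O[Si](C)(C)C(C)(C)C)[C@H]32 | intermediate
14 | dauca-2,8-diene-4,6-diol (configuration as in 13) | O[C@@]2(C(C)C)C=C[C@]3(C)CC=C(C)C[C@@H](O)[C@H]32 | intermediate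
15 | (1R,4R,5S,6R)-dauc-8-ene-4,6-diol | O[C@@]2(C(C)C)CC[C@]3(C)CC=C(C)C[C@@H](O)[C@H]32 | intermediate
16 | (1R,4R,5R)-4-hydroxydauc-8-en-6-one | O[C@@]2(C(C)C)CC[C@]3(C)CC=C(C)CC(=O)[C@H]32 | intermediate
17 | (1R,4R,5S,6S)-dauc-8-ene-4,6-diol | O[C@@]2(C(C)C)CC[C@]3(C)CC=C(C)C[C@H](O)[C@H]32 | intermediate
18 | (1R,4R,5S,6S)-6-(triethylsilyloxy)dauc-8-en-4-ol | O[C@@]2(C(C)C)CC[C@]3(C)CC=C(C)C[C@H](O[Si](CC)(CC)CC)[C@H]32 | intermediate
19 | vanillic acid | COc1cc(C(=O)O)ccc1O | starting material
20 | benzyl 4-(benzyloxy)-3-methoxybenzoate (formed in the flask) | COc1cc(C(=O)OCc2ccccc2)ccc1OCc1ccccc1 | intermediate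
21 | 4-(benzyloxy)-3-methoxybenzoic acid | COc1cc(C(=O)O)ccc1OCc1ccccc1 | intermediate
22 | 4-(benzyloxy)-3-methoxybenzoyl chloride | COc1cc(C(Cl)=O)ccc1OCc1ccccc1 | intermediate
23 | lithium alkoxide of 18 (formed in the flask) | [Li]O[C@@]2(C(C)C)CC[C@]3(C)CC=C(C)C[C@H](O[Si](CC)(CC)CC)[C@H]32 | intermediate
24 | (1R,4R,5S,6S)-6-(triethylsilyloxy)dauc-8-en-4-yl 4-(benzyloxy)-3-methoxybenzoate | COc1cc(C(=O)O[C@@]2(C(C)C)CC[C@]3(C)CC=C(C)C[C@H](O[Si](CC)(CC)CC)[C@H]32)ccc1OCc1ccccc1 | intermediate
25 | (1R,4R,5S,6S)-6-hydroxydauc-8-en-4-yl 4-(benzyloxy)-3-methoxybenzoate | COc1cc(C(=O)O[C@@]2(C(C)C)CC[C@]3(C)CC=C(C)C[C@H](O)[C@H]32)ccc1OCc1ccccc1 | intermediate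
26 | (1R,4R,5S,6S,8R,9S)-8,9-epoxy-6-hydroxydaucan-4-yl 4-(benzyloxy)-3-methoxybenzoate | COc1cc(C(=O)O[C@@]2(C(C)C)CC[C@]3(C)C[C@@H]4O[C@]4(C)C[C@H](O)[C@H]32)ccc1OCc1ccccc1 | intermediate
27 | (1R,4R,5S,6S,8R,9S)-8,9-epoxy-6-hydroxydaucan-4-yl 4-hydroxy-3-methoxybenzoate | COc1cc(C(=O)O[C@@]2(C(C)C)CC[C@]3(C)C[C@@H]4O[C@]4(C)C[C@H](O)[C@H]32)ccc1O | target

## Step count and risks

Total: 20 steps. Longest linear sequence: 18 steps (steps 1–14 and 17–20, from p-xylene 1); steps 15 and 16 are the side branch from vanillic acid 19.

**Step 9 (key step, proposed new method).** The most likely failure is that the enone never enters the metallacycle. Its isobutyryl group is twisted out of conjugation by the two flanking substituents and its β-carbon is fully substituted, so zerovalent nickel may consume alkyne 12 by oligomerisation instead. Two further failure processes are protonation of the alkenylnickel before it reaches the crowded ketone (ring A not closed) and delivery of the C5 proton on the face away from nickel (cis fusion).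

Fallback by known chemistry, setting out from 11 and returning at 15, builds the two carbons one bond at a time:
- BF3-promoted conjugate addition of a vinylcopper reagent (vinylmagnesium bromide, CuI, BF3·OEt2, THF, −78 °C) anti to the C6 silyloxy group, with kinetic protonation of the enolate on the same face, should give 1-[7-(tert-butyldimethylsilyloxy)-2-ethenyl-2,5-dimethylcyclohept-4-en-1-yl]-2-methylpropan-1-one F1.
- Hydroboration of the vinyl group alone with 9-borabicyclo[3.3.1]nonane and oxidation with NaBO3 gives the corresponding 2-(2-hydroxyethyl) ketone F2.
- I2, PPh3 and imidazole convert it into the 2-(2-iodoethyl) ketone F3.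
- SmI2 in THF–HMPA closes ring A by an intramolecular Barbier reaction, isopropyl again turning away from the angular methyl, to give 6-(tert-butyldimethylsilyloxy)dauc-8-en-4-ol F4.
- TBAF releases 15, so steps 10 and 11 are not needed.

**Step 17.** The tertiary alkoxide 23, wedged between isopropyl and the ring fusion, may be acylated so slowly that migration of the silyl group from O6 or decomposition of the acid chloride wins. Fallback from 18, returning at 24: the sodium alkoxide of 18 (NaH, toluene) is combined under CO (1 atm) with 1-(benzyloxy)-4-iodo-2-methoxybenzene F5, made by O-benzylation of the commercial iodophenol, using Pd(OAc)2 and Xantphos at 80 °C. In this alkoxycarbonylation the alkoxide binds a divalent acylpalladium intermediate and the ester C–O bond forms by reductive elimination, not by attack of a hindered nucleophile on a free acyl halide.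

**Step 3.** Water may capture the bromoallyl cation at its methyl-bearing terminus, where more positive charge resides, and give the transposed tertiary alcohol; proton loss toward a cycloheptatriene is the second danger. Fallback from 3, returning at 5: the opening is run as before and the tertiary isomer 2-bromo-1,5-dimethylcyclohepta-2,5-dien-1-ol F6 is not separated. Pyridinium chlorochromate, [C5H5NH][CrO3Cl], in CH2Cl2 converts it by Babler–Dauben oxidative 1,3-transposition into dienone 5, the ketone that any 4 in the mixture also gives, so step 4 is merged into this operation.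

**Step 13.** The tertiary C4 hydroxyl may exchange onto boron too slowly for internal delivery, leaving no reduction or an unselective background reduction; the β-hydroxy ketone 16 may also suffer retro-aldol cleavage on prolonged exposure. Fallback from 15, returning at 17 without passing through 16: Mitsunobu inversion of the secondary C6 hydroxyl (4-nitrobenzoic acid, PPh3, diisopropyl azodicarboxylate, toluene) gives (1R,4R,5S,6S)-4-hydroxydauc-8-en-6-yl 4-nitrobenzoate F7, the tertiary hydroxyl being inert, and K2CO3 in MeOH releases 17.

## Further compounds

F1 | step 9 | 1-[7-(tert-butyldimethylsilyloxy)-2-ethenyl-2,5-dimethylcyclohept-4-en-1-yl]-2-methylpropan-1-one (vinyl trans to silyloxy and to acyl) | CC(C)C(=O)[C@@H]1[C@H](O[Si](C)(C)C(C)(C)C)CC(C)=CC[C@@]1(C)C=C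
F2 | step 9 | 1-[7-(tert-butyldimethylsilyloxy)-2-(2-hydroxyethyl)-2,5-dimethylcyclohept-4-en-1-yl]-2-methylpropan-1-one | CC(C)C(=O)[C@@H]1[C@H](O[Si](C)(C)C(C)(C)C)CC(C)=CC[C@@]1(C)CCO
F3 | step 9 | 1-[7-(tert-butyldimethylsilyloxy)-2-(2-iodoethyl)-2,5-dimethylcyclohept-4-en-1-yl]-2-methylpropan-1-one | CC(C)C(=O)[C@@H]1[C@H](O[Si](C)(C)C(C)(C)C)CC(C)=CC[C@@]1(C)CCI
F4 | step 9 | 6-(tert-butyldimethylsilyloxy)dauc-8-en-4-ol (configuration as in 15) | O[C@@]2(C(C)C)CC[C@]3(C)CC=C(C)C[C@@H](O[Si](C)(C)C(C)(C)C)[C@H]32
F5 | step 17 | 1-(benzyloxy)-4-iodo-2-methoxybenzene | COc1cc(I)ccc1OCc1ccccc1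
F6 | step 3 | 2-bromo-1,5-dimethylcyclohepta-2,5-dien-1-ol (racemic) | CC1(O)CC=C(C)CC=C1Br
F7 | step 13 | (1R,4R,5S,6S)-4-hydroxydauc-8-en-6-yl 4-nitrobenzoate | O[C@@]2(C(C)C)CC[C@]3(C)CC=C(C)C[C@H](OC(=O)c4ccc(cc4)[N+](=O)[O-])[C@H]32
A1 | alternative 1 | methyl 4-ethoxy-8a-methyl-3-oxo-1,2,3,5,8,8a-hexahydroazulene-6-carboxylate (C1 as in the target) | O=C2CC[C@]3(C)CC=C(C(=O)OC)CC(OCC)=C32
A2 | alternative 1 | 2-(1-ethoxyethenyl)-3-methylcyclopent-2-en-1-one | CCOC(=C)C1=C(C)CCC1=O
A3 | alternative 1 | methyl 2-diazobut-3-enoate | COC(=O)C(=[N+]=[N-])C=C
A4 | alternative 2 | ring A-fused isoxazoline of the dauc-8-ene skeleton (C4 as C=N carbon, ring oxygen on C6; C1 and C6 as in the target, C5 epimeric) | C1(=NO[C@H]2CC(C)=CC[C@@]3(C)CC1)[C@@H]23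
A5 | alternative 2 | 3-(1,5-dimethylcyclohepta-2,5-dien-1-yl)propanal oxime (quaternary carbon as C1 of the target) | ON=CCC[C@@]1(C)C=CCC(C)=CC1
A6 | alternative 3 | 4-(triethylsilyloxy)dauc-8-en-6-one (C1, C4, C5 as in the target) | CC[Si](CC)(CC)O[C@@]2(C(C)C)CC[C@]3(C)CC=C(C)CC(=O)[C@H]32
A7 | alternative 3 | 6-hydroxy-1,8-dimethyl-4-(propan-2-yl)-4-(triethylsilyloxy)bicyclo[4.4.0]dec-8-en-5-yl methanesulfonate (cis-fused; methyl, both ring oxygens on C4 and C6 and the mesylate on one face) | CC[Si](CC)(CC)O[C@@]1(C(C)C)CC[C@]2(C)CC=C(C)C[C@]2(O)[C@H]1OS(C)(=O)=O
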